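**Retrosynthetic overview**
- The target, 3-[(2R)-2-hydroxyheptadecyl]-5-methoxyphenol, is traced back (desilylation, decarboxylation, ester hydrolysis, O-methylation) to methyl 2,4-dihydroxy-6-[(R)-2-silyloxyheptadecyl]benzoate. The ester sits on the ring CH between the side chain and the future free phenol, tells the two ring oxygens apart, and later leaves as CO2.
- The benzene ring, the only ring, is formed in step 6 by C2–C7 intramolecular aldol condensation and aromatization of linear methyl (R)-9-silyloxy-3,5,7-trioxotetracosanoate.
- The triketo ester comes from C6–C7 acylation of the trianion of methyl 3,5-dioxohexanoate with the Weinreb amide of (R)-3-silyloxyoctadecanoic acid.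
- The (R)-carbinol comes from Ru–(R)-BINAP hydrogenation of methyl 3-oxooctadecanoate, itself made from palmitoyl chloride and Meldrum's acid.
- Feature used: ring oxygens at C3 (OH) and C5 (OMe) are meta to each other and to ring C1 bearing the CH2, and the chain has OH on its C2. Oxygen on every second carbon is the pattern of an unfolded poly-β-carbonyl chain.

Key step: step 6

Remark: methyl 3,5-dioxohexanoate is treated as a purchased material; if supply fails it is accessible in one step from dehydroacetic acid by Mg(OMe)2-mediated methanolysis.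

**Step 1**
Reactants: 1 palmitoyl chloride; 2 Meldrum's acid
Product: 4 methyl 3-oxooctadecanoate, via acyl Meldrum's acid 3 (not isolated)
Conditions: pyridine (2.2 equiv), CH2Cl2, 0 °C → rt; then MeOH, reflux
Reagents that add atoms: methanol, CO
Why: C-acylation of Meldrum's acid followed by methanolysis (acylketene formation with loss of acetone and CO2, then trapping by methanol) is the standard Meldrum's acid route to β-keto esters and extends the C16 acid chloride by two carbons.

**Step 2**
Reactants: 4 methyl 3-oxooctadecanoate
Product: 5 methyl (R)-3-hydroxyoctadecanoate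
Conditions: RuCl2[(R)-BINAP] (0.1 mol %), H2 (50 atm), MeOH, 50 °C
Reagents that add atoms: none
Why: Noyori asymmetric hydrogenation of a β-keto ester, in which the ester carbonyl and the ketone chelate ruthenium so that the (R)-BINAP ligand exposes one ketone face to hydride and the (R)-carbinol should form, the sense established for simple 3-oxoalkanoates whose CH2CO2Me group outranks the alkyl chain.

**Step 3**
Reactants: 5 methyl (R)-3-hydroxyoctadecanoate
Product: 6 methyl (R)-3-(tert-butyldimethylsilyloxy)octadecanoate
Conditions: TBSCl, imidazole, DMF, rt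
Reagents that add atoms: tert-butyldimethylsilyl chloride, CC(C)(C)[Si](C)(C)Cl
Why: Imidazole-promoted silylation of a secondary alcohol protects the carbinol against elimination and lactonization in all later steps without touching the stereocenter.

**Step 4**
Reactants: 6 methyl (R)-3-(tert-butyldimethylsilyloxy)octadecanoate
Product: 7 (R)-3-(tert-butyldimethylsilyloxy)-N-methoxy-N-methyloctadecanamide
Conditions: MeNH(OMe)·HCl (1.6 equiv), iPrMgCl (3.2 equiv), THF, −20 → 0 °C
Reagents that add atoms: N,O-dimethylhydroxylamine hydrochloride, CNOC.Cl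
Why: Direct ester-to-Weinreb-amide aminolysis with the chloromagnesium amide made in the flask from the amine hydrochloride and iPrMgCl is fast at low temperature and leaves the β-silyloxy group and the stereocenter untouched.

**Step 5**
Reactants: 7 (R)-3-(tert-butyldimethylsilyloxy)-N-methoxy-N-methyloctadecanamide; 8 methyl 3,5-dioxohexanoate
Product: 10 methyl (R)-9-(tert-butyldimethylsilyloxy)-3,5,7-trioxotetracosanoate, via trilithium trienolate 9 (not isolated)
Conditions: 8 (1.5 equiv), LiN(iPr)2 (4.6 equiv), THF, −78 → 0 °C; then 7, −78 → −20 °C; AcOH quench at −78 °C, pH 5 work-up; used crude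
Reagents that add atoms: none
Why: C-acylation of a 1,3,5-tricarbonyl trianion at its terminal, last-formed and most nucleophilic carbanion (polyanion Claisen-type condensation), with the Weinreb amide giving a chelated tetrahedral adduct that survives until the acidic quench and so prevents both over-addition and proton transfer from product to trianion.

**Step 6**
Reactants: 10 methyl (R)-9-(tert-butyldimethylsilyloxy)-3,5,7-trioxotetracosanoate
Product: 12 methyl 2,4-dihydroxy-6-[(R)-2-(tert-butyldimethylsilyloxy)heptadecyl]benzoate, via cyclic aldol adduct 11 (not isolated)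
Conditions: K2CO3 (1.5 equiv), MeOH, 0 °C → rt; then AcOH to pH 5
Reagents that add atoms: none
Why: Carbonate sets up the enolates of the chain in equilibrium, the C2 carbon (flanked by the ester and the C3 ketone) adds to the C7 ketone, the β-hydroxy ketone 11 loses water by E1cB and the two remaining ring ketones enolize, which makes the sequence irreversible. The closest known reaction type is the mild-base aldol cyclization and aromatization of 3,5,7-triketo esters to 6-substituted 2,4-dihydroxybenzoates (biomimetic resorcylate synthesis). The six-membered carbocycle closes in a 6-(enolendo)-exo-trig mode, with the C2=C3 enolate inside the new ring and the C7 carbonyl oxygen outside it. No lasting stereocenter is created, since the two sp3 ring centers of 11 are erased on aromatization, and C9 is not enolizable and should keep its (R) configuration. The step must prefer C2-to-C7 aldol closure over C6-to-C1 Claisen closure, O-cyclization to pyrones, C8-to-C3 aldol closure and β-elimination of the C9 silyloxy group; this is secured because C2 is doubly activated while C8 is activated by one carbonyl only, because potassium carbonate in methanol is too weak and too poorly chelating to drive methoxide expulsion from the ester, and because low temperature and the absence of strong acid or strong base keep pyrone formation and elimination slow.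

**Step 7**
Reactants: 12 methyl 2,4-dihydroxy-6-[(R)-2-(tert-butyldimethylsilyloxy)heptadecyl]benzoate
Product: 13 methyl 2-hydroxy-4-methoxy-6-[(R)-2-(tert-butyldimethylsilyloxy)heptadecyl]benzoate
Conditions: MeI (1.05 equiv), K2CO3 (1.1 equiv), acetone, rt → 40 °C
Reagents that add atoms: iodomethane, CI
Why: Williamson O-methylation that is regioselective because the hydroxyl ortho to the ester is held in a hydrogen bond to the carbonyl and is less acidic, so with about one equivalent of base and iodomethane only the para hydroxyl should react, as is usual for 2,4-dihydroxybenzoates.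

**Step 8**
Reactants: 13 methyl 2-hydroxy-4-methoxy-6-[(R)-2-(tert-butyldimethylsilyloxy)heptadecyl]benzoate
Product: 14 2-hydroxy-4-methoxy-6-[(R)-2-(tert-butyldimethylsilyloxy)heptadecyl]benzoic acid
Conditions: KOH (10 equiv), EtOH–H2O (3:1), reflux; then 0 °C, 1 M HCl to pH 3–4, rapid extraction
Reagents that add atoms: potassium hydroxide, [K+].[OH-]
Why: Acyl–oxygen saponification, which needs hot concentrated alkali because the ester is flanked by two ortho substituents and deactivated by the ortho phenoxide, conditions that a secondary alkyl silyl ether and an aryl methyl ether are expected to tolerate, while the cold and brief acidification keeps the silyl ether on so that the acid cannot lactonize onto the side-chain oxygen.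

**Step 9**
Reactants: 14 2-hydroxy-4-methoxy-6-[(R)-2-(tert-butyldimethylsilyloxy)heptadecyl]benzoic acid
Product: 15 3-[(R)-2-(tert-butyldimethylsilyloxy)heptadecyl]-5-methoxyphenol
Conditions: quinoline, 170 °C, Ar; cold dilute HCl wash
Reagents that add atoms: none
Why: Thermal protodecarboxylation of an electron-rich salicylic acid, in which ipso protonation at the carbon ortho to the hydroxyl and para to the methoxy group gives a cyclohexadienone β-keto acid that expels CO2, and quinoline buffers the acid so that the silyl ether is not exposed to hot free acid.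

**Step 10**
Reactants: 15 3-[(R)-2-(tert-butyldimethylsilyloxy)heptadecyl]-5-methoxyphenol
Product: 16 (R)-1-(3-hydroxy-5-methoxyphenyl)heptadecan-2-ol
Conditions: p-TsOH·H2O (0.2 equiv), MeOH–CH2Cl2 (1:1), rt → 35 °C
Reagents that add atoms: none
Why: Acid-catalysed methanolysis of the silyl ether, safe at this stage because the carboxyl group is gone and no lactone can form, and stereoretentive because the C–O bond of the carbinol is never broken.

**Compound list**
1 | palmitoyl chloride (hexadecanoyl chloride) | CCCCCCCCCCCCCCCC(=O)Cl | starting material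
2 | Meldrum's acid (2,2-dimethyl-1,3-dioxane-4,6-dione) | CC1(C)OC(=O)CC(=O)O1 | starting material
3 | 5-(1-hydroxyhexadecylidene)-2,2-dimethyl-1,3-dioxane-4,6-dione (acyl Meldrum's acid, enol form) | CCCCCCCCCCCCCCCC(O)=C1C(=O)OC(C)(C)OC1=O | intermediate
4 | methyl 3-oxooctadecanoate | CCCCCCCCCCCCCCCC(=O)CC(=O)OC | intermediate
5 | methyl (R)-3-hydroxyoctadecanoate | CCCCCCCCCCCCCCC[C@@H](O)CC(=O)OC | intermediate
6 | methyl (R)-3-(tert-butyldimethylsilyloxy)octadecanoate | CCCCCCCCCCCCCCC[C@@H](O[Si](C)(C)C(C)(C)C)CC(=O)OC | intermediate
7 | (R)-3-(tert-butyldimethylsilyloxy)-N-methoxy-N-methyloctadecanamide | CCCCCCCCCCCCCCC[C@@H](O[Si](C)(C)C(C)(C)C)CC(=O)N(C)OC | intermediate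
8 | methyl 3,5-dioxohexanoate | CC(=O)CC(=O)CC(=O)OC | starting material
9 | trilithium trienolate (trianion) of methyl 3,5-dioxohexanoate | C=C(O[Li])C=C(O[Li])C=C(O[Li])OC | intermediate
10 | methyl (R)-9-(tert-butyldimethylsilyloxy)-3,5,7-trioxotetracosanoate (drawn as the triketo tautomer) | CCCCCCCCCCCCCCC[C@@H](O[Si](C)(C)C(C)(C)C)CC(=O)CC(=O)CC(=O)CC(=O)OC | intermediate
11 | methyl 2-hydroxy-2-[(R)-2-(tert-butyldimethylsilyloxy)heptadecyl]-4,6-dioxocyclohexane-1-carboxylate (ring stereocenters undefined) | CCCCCCCCCCCCCCC[C@@H](O[Si](C)(C)C(C)(C)C)CC1(O)CC(=O)CC(=O)C1C(=O)OC | intermediate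
12 | methyl 2,4-dihydroxy-6-[(R)-2-(tert-butyldimethylsilyloxy)heptadecyl]benzoate | CCCCCCCCCCCCCCC[C@@H](O[Si](C)(C)C(C)(C)C)Cc1cc(O)cc(O)c1C(=O)OC | intermediate
13 | methyl 2-hydroxy-4-methoxy-6-[(R)-2-(tert-butyldimethylsilyloxy)heptadecyl]benzoate | CCCCCCCCCCCCCCC[C@@H](O[Si](C)(C)C(C)(C)C)Cc1cc(OC)cc(O)c1C(=O)OC | intermediate
14 | 2-hydroxy-4-methoxy-6-[(R)-2-(tert-butyldimethylsilyloxy)heptadecyl]benzoic acid | CCCCCCCCCCCCCCC[C@@H](O[Si](C)(C)C(C)(C)C)Cc1cc(OC)cc(O)c1C(=O)O | intermediate
15 | 3-[(R)-2-(tert-butyldimethylsilyloxy)heptadecyl]-5-methoxyphenol | CCCCCCCCCCCCCCC[C@@H](O[Si](C)(C)C(C)(C)C)Cc1cc(OC)cc(O)c1 | intermediate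
16 | (R)-1-(3-hydroxy-5-methoxyphenyl)heptadecan-2-ol | CCCCCCCCCCCCCCC[C@@H](O)Cc1cc(O)cc(OC)c1 | target

**Total step count:** 10
**Longest linear sequence:** 10 steps (from palmitoyl chloride; methyl 3,5-dioxohexanoate enters at step 5)

**Steps most likely to fail**

Step 6 (key step). The chain may close through the wrong atoms (C6 onto the ester carbonyl, or an enol oxygen onto a carbonyl to give pyrones), or base may expel the C9 silyloxy group by elimination before the aldol closes. The fallback sets out from Weinreb amide 7 and comes back at resorcylate 12, with the carboxyl locked in a dioxinone so that neither Claisen nor pyrone closure is possible. Commercial 2,2,6-trimethyl-4H-1,3-dioxin-4-one is deprotonated with LiN(SiMe3)2 and C-acylated with acetyl chloride to give 2,2-dimethyl-6-(2-oxopropyl)-4H-1,3-dioxin-4-one F1. Its dianion (LiN(iPr)2, THF, −78 °C) is acylated at the terminal carbon by 7 to give 6-[(R)-6-(tert-butyldimethylsilyloxy)-2,4-dioxohenicosyl]-2,2-dimethyl-4H-1,3-dioxin-4-one F2. Triethylamine in CH2Cl2 at room temperature should aromatize this to 7-hydroxy-2,2-dimethyl-5-[(R)-2-(tert-butyldimethylsilyloxy)heptadecyl]-4H-benzo[d][1,3]dioxin-4-one F3. K2CO3 in methanol then opens the dioxinone to 12.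

Step 5. Proton transfer from the α-methylene of the Weinreb amide to the strongly basic terminal carbanion, followed by loss of silanolate, or an incomplete third deprotonation, may outrun C-acylation. The fallback sets out from 7 and comes back at triketo ester 10, replacing the acylation by an aldol addition and oxidation. Reduction of 7 with iBu2AlH (THF, −78 °C) gives (R)-3-(tert-butyldimethylsilyloxy)octadecanal F4, which an enolate attacks far faster than it deprotonates. Addition of trianion 9 at −78 °C gives methyl (9R)-9-(tert-butyldimethylsilyloxy)-7-hydroxy-3,5-dioxotetracosanoate F5 as a C7 epimer mixture. Dess–Martin periodinane (CH2Cl2, 0 °C) oxidizes the C7 carbinol to give 10.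

Step 8. Hydrolysis of the hindered, chelated ester may stall; under harsher alkali the silyl group may be lost, and the freed hydroxyl then closes onto the carboxyl as a six-membered lactone. The fallback sets out from ester 13 and comes back at acid 14, cleaving the alkyl–oxygen bond instead of the acyl–oxygen bond. LiI in refluxing pyridine attacks the ester methyl group by SN2, which is insensitive to crowding at the carbonyl and free of hydroxide. This gives lithium 2-hydroxy-4-methoxy-6-[(R)-2-(tert-butyldimethylsilyloxy)heptadecyl]benzoate F6, and cold acidification to pH 3–4 gives 14.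

**Further compounds**
F1 | step 6 | 2,2-dimethyl-6-(2-oxopropyl)-4H-1,3-dioxin-4-one | CC(=O)CC1=CC(=O)OC(C)(C)O1
F2 | step 6 | 6-[(R)-6-(tert-butyldimethylsilyloxy)-2,4-dioxohenicosyl]-2,2-dimethyl-4H-1,3-dioxin-4-one | CCCCCCCCCCCCCCC[C@@H](O[Si](C)(C)C(C)(C)C)CC(=O)CC(=O)CC1=CC(=O)OC(C)(C)O1
F3 | step 6 | 7-hydroxy-2,2-dimethyl-5-[(R)-2-(tert-butyldimethylsilyloxy)heptadecyl]-4H-benzo[d][1,3]dioxin-4-one | CCCCCCCCCCCCCCC[C@@H](O[Si](C)(C)C(C)(C)C)Cc1cc(O)cc2OC(C)(C)OC(=O)c12
F4 | step 5 | (R)-3-(tert-butyldimethylsilyloxy)octadecanal | CCCCCCCCCCCCCCC[C@@H](O[Si](C)(C)C(C)(C)C)CC=O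
F5 | step 5 | methyl (9R)-9-(tert-butyldimethylsilyloxy)-7-hydroxy-3,5-dioxotetracosanoate (C7 epimers) | CCCCCCCCCCCCCCC[C@@H](O[Si](C)(C)C(C)(C)C)CC(O)CC(=O)CC(=O)CC(=O)OC
F6 | step 8 | lithium 2-hydroxy-4-methoxy-6-[(R)-2-(tert-butyldimethylsilyloxy)heptadecyl]benzoate | [Li+].CCCCCCCCCCCCCCC[C@@H](O[Si](C)(C)C(C)(C)C)Cc1cc(OC)cc(O)c1C(=O)[O-]
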